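All runs were computed with constants of no real substance.

Time is what I can still give the birch flask, and second reagent is what I could still add to it, so my next step is a choice between the two.

| flask | starting material | partner | second reagent | remark | time |
|---|---|---|---|---|---|
| birch | 0.050 M | 2 equiv (in portions, 4) | 1.5 equiv | the very flask that is asked about, followed so far; portions every 1.0 h |  |
| elm | 0.050 M | 2 equiv (in portions, 4) | 2.2 equiv | run made earlier; portions every 1.0 h |  |
| flask | 0.050 M | 2.00 equiv (in portions, 4) | 1.50 equiv | the portions of partner follow each other after 1.0 h, the first at the start | 15 d |

- birch (time / h: starting material / %, target / %, isomer of the product / %): 1.50: 80.2, 4.9, 1.3; 4.00: 37.4, 26.6, 8.3; 8.00: 10.4, 57.0, 15.3; 12.0: 3.8, 70.8, 16.5; 20.0: 0.8, 82.1, 15.0; 25.0: 0.4, 83.7, 14.6; 30.0: 0, 84.7, 14.2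
- elm (time / d: starting material / %, target / %, isomer of the product / %): 0.833: 0.2, 84.4, 15.0; 2.50: 0.1, 85.7, 14.2; 4.00: 0.1, 85.6, 14.4; 6.00: 0.3, 85.8, 14.1; 10.0: 0, 85.6, 14.4; 12.0: 0.2, 85.2, 14.3; 15.0: 0.2, 86.4, 14.1

(each reading ± 0.3 percentage points)

- a reading or a percentage of target counts all its forms, free or not
- the reaction counts as stopped when no species that holds the starting material changes by six tenths of a point or more over the second half of the time

* at 15 d, what has stopped the reaction, if anything has (all of the starting material has reacted / the partner has run out first / it is still moving / forward and back rates have come level / the second reagent has run out first)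
* how much of the starting material has reacted by 15 d
* how much target there is at 15 d, in percent of the starting material charged
* how much isomer of the product there is at 15 d, in percent of the starting material charged
* amount of target if the flask were left three thousand times as long, in percent of the starting material charged

At 30.0 h birch already reads 98.9% as target plus isomer, with starting material at 0%. Its isomer reached a reading of 16.5% at 12.0 h and came back to 14.2%, so isomer goes back to target as well as forming from it. Where those two rates run level, their quotient is one and time drops out of the amounts, which is thermodynamic rather than kinetic control.

Elm looks like that state: from 2.50 d to 15.0 d its isomer stays between 14.1% and 14.4%. Elm's mean isomer share over those readings, times its charge of starting material, comes to 7.13 mM. I call this the resting isomer level, and I keep it as a concentration so that it can be held against another charge.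

Birch's isomer at 30.0 h reads 7.10 mM with 1.5 equiv of second reagent, where elm had 2.2 equiv, so elm's extra reagent shows no visible change in this level. I therefore add nothing to birch and leave it standing. The level over birch's charge gives me 14.3% isomer, and the remainder, 85.7%, is target.

The forecast gives 85.7% target, 14.3% isomer and 100% conversion at 15 d, with 85.7% target after a far longer wait; its verdict on the end is: all of the starting material has reacted. It says of elm's charge that “the extra reagent seems not to shift it”. Its target and isomer figures are the ones I reckon.

The flask gives 85.7% target and 14.3% isomer, with 100% reacted, and 85.7% target after the long wait; the verdict is: all of the starting material has reacted. Of the target counted, 77.3% of the starting material charged stands as crystals.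

    starting material + partner → intermediate (k = 0.0860 M⁻¹ min⁻¹)
    second reagent + intermediate → target (k = 0.140 M⁻¹ min⁻¹)
    target ⇌ isomer of the product (K = 1.70, k = 0.00650 min⁻¹)
    crystals ⇌ target, rate k4*(cs4 - [target]) while solid is left; crystals form when [target] > cs4 (solubility = 4.20 mM, k = 0.0390 min⁻¹)

Over the flask's charge of 0.050 M, the resting isomer level gave me 14.3%. The flask's isomer, taken as a concentration of the whole charge, comes to 7.15 mM, and the solubility of target, 4.2 mM, times the constant of the isomer step, 1.7, gives 7.14 mM.

In the neighbour charged with 0.12 M of starting material, the carried level gives 5.94% isomer. The computed neighbour holds 5.95% isomer and 94.0% target.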